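**Plan**
1. Retrosynthesis: the C(=O)–CH2 bond of the dihydrocaffeoyl amide on the acylated inner nitrogen is cut first, giving an N,N-dialkylcarbamoyl radical (from an oxamic acid) and the vinyl group of O-acetylated 4-vinylcatechol. The remaining oxamic acid is cut at the bond between the central butylene chain and the unacylated inner nitrogen (reductive amination), then at the terminal amide C–N bond and at the N–CH2 bond of the aminopropyl arm.
2. Forward: Cbz-β-aminopropanal and 4-aminobutanal diethyl acetal give the N–C3–N–C4 chain, and the inner nitrogen is oxalylated. The unmasked aldehyde is joined to benzyl-protected N-(3-aminopropyl)dihydrocaffeamide to complete the spermine chain as an oxamic acid. Decarboxylative hydrocarbamoylation of 3,4-diacetoxystyrene then builds the second dihydrocaffeoyl unit, and one acidic methanolysis/hydrogenolysis frees all groups.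
3. Enabling feature: in the tertiary amide N–C(=O)–CH2–CH2–aryl, the two methylene carbons between the carbonyl and the 3,4-dioxygenated benzene ring are the vinyl group of a styrene (decarboxylated caffeic acid). Radical attack at its terminal carbon leaves the unpaired electron on the carbon bound to the benzene ring, and the carbonyl carbon on nitrogen is available as a carbamoyl radical by loss of CO2 from N–C(=O)–CO2H.
4. Helpers: the extra carboxyl group (lost as CO2 in the event); two acetates on the vinylcatechol (they keep the alkene from being oxidised and are removed by methanolysis); Cbz and benzyl groups (removed by hydrogenolysis).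
5. Stereochemistry: the chain is acyclic and the target has no stereocentre and no stereogenic double bond, so nothing has to be set.

Key step: step 8

Assumption: since the target is achiral, "single enantiomer" is taken to mean the molecule as drawn; it would be handled as its dihydrochloride, and the free base is the structure given.

**Step 1**
Reactants: 1 caffeic acid
Product: 3 3,4-diacetoxystyrene (4-ethenyl-1,2-phenylene diacetate), via 4-vinylcatechol 2 (not isolated)
Conditions: Et3N (3 equiv), BHT (trace), DMF, 100 °C; then Ac2O (3 equiv), 0 °C → rt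
Reagents that add atoms: acetic anhydride, CC(=O)OC(C)=O
Why: Base-mediated decarboxylation of a 4-hydroxycinnamic acid through its quinone methide tautomer should give the vinylcatechol, which is trapped at once by O-acetylation before it can polymerise or oxidise.

**Step 2**
Reactants: 4 dihydrocaffeic acid [3-(3,4-dihydroxyphenyl)propanoic acid]
Product: 5 benzyl 3-[3,4-bis(benzyloxy)phenyl]propanoate
Conditions: BnBr (3.3 equiv), K2CO3 (4 equiv), DMF, N2, 60 °C
Reagents that add atoms: benzyl bromide, BrCc1ccccc1
Why: Williamson etherification of both phenols and alkylation of the carboxylate should proceed together under standard carbonate conditions.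

**Step 3**
Reactants: 5 benzyl 3-[3,4-bis(benzyloxy)phenyl]propanoate; 6 1,3-diaminopropane
Product: 7 N-(3-aminopropyl)-3-[3,4-bis(benzyloxy)phenyl]propanamide
Conditions: 6 (10 equiv, neat), 80 °C; excess 6 removed in vacuo
Reagents that add atoms: none
Why: Ester aminolysis with a large excess of the diamine should give the mono-amide only, and the aryl benzyl ethers are inert.

**Step 4**
Reactants: 8 4-aminobutanal diethyl acetal (4,4-diethoxybutan-1-amine); 9 benzyl N-(3-oxopropyl)carbamate
Product: 11 benzyl N-[3-(4,4-diethoxybutylamino)propyl]carbamate, via acetal imine 10 (not isolated)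
Conditions: 8 (1.5 equiv), 3 Å MS, MeOH, rt; then NaBH4, 0 °C
Reagents that add atoms: none
Why: Stepwise reductive amination (imine formed first, then borohydride) with the cheap amine in excess should give clean mono-alkylation, and the acetal and the carbamate survive.

**Step 5**
Reactants: 11 benzyl N-[3-(4,4-diethoxybutylamino)propyl]carbamate
Product: 12 ethyl 2-[[3-(benzyloxycarbonylamino)propyl](4,4-diethoxybutyl)amino]-2-oxoacetate
Conditions: ethyl chlorooxoacetate (1.1 equiv), Et3N, CH2Cl2, 0 °C
Reagents that add atoms: ethyl chlorooxoacetate, CCOC(=O)C(Cl)=O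
Why: N-acylation with an acid chloride should take place only at the single basic secondary amine, since the carbamate N–H is not nucleophilic; this step brings in the carbon that becomes the amide carbonyl together with its traceless carboxyl activator.

**Step 6**
Reactants: 12 ethyl 2-[[3-(benzyloxycarbonylamino)propyl](4,4-diethoxybutyl)amino]-2-oxoacetate
Product: 14 2-[[3-(benzyloxycarbonylamino)propyl](4-oxobutyl)amino]-2-oxoacetic acid, via lithium oxamate acetal 13 (not isolated)
Conditions: LiOH·H2O (1.5 equiv), THF–H2O, 0 °C; then 2 M aq. HCl to pH 1, rt; EtOAc extraction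
Reagents that add atoms: lithium hydroxide, [Li+].[OH-]; water, O
Why: Saponification of the strongly electrophilic oxamate ester is much faster than attack on the carbamate, and the subsequent acid-catalysed acetal hydrolysis unmasks the aldehyde; removing the ester before any free amine is introduced avoids later oxamide formation.

**Step 7**
Reactants: 14 2-[[3-(benzyloxycarbonylamino)propyl](4-oxobutyl)amino]-2-oxoacetic acid; 7 N-(3-aminopropyl)-3-[3,4-bis(benzyloxy)phenyl]propanamide
Product: 17 2-[[3-(benzyloxycarbonylamino)propyl][4-[benzyloxycarbonyl[3-[3-[3,4-bis(benzyloxy)phenyl]propanoylamino]propyl]amino]butyl]amino]-2-oxoacetic acid, via imine acid 15 (not isolated), via secondary amino acid 16 (not isolated)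
Conditions: 7 (1.2 equiv), Et3N (1.1 equiv), 3 Å MS, MeOH, rt; NaBH4, 0 °C; then solvent switch to THF–aq. NaHCO3, CbzCl, 0 °C; 1 M HCl to pH 2, EtOAc extraction
Reagents that add atoms: benzyl chloroformate, O=C(Cl)OCc1ccccc1
Why: Stepwise reductive amination joins the two chain halves (borohydride leaves the carboxylate salt and the tertiary oxamide untouched), and Schotten–Baumann Cbz protection of the new secondary amine in the same pot gives the only acidic lipophilic component, separable by acid–base extraction.

**Step 8**
Reactants: 17 the bis-Cbz oxamic acid from step 7; 3 3,4-diacetoxystyrene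
Product: 18 4-[3-[[3-(benzyloxycarbonylamino)propyl][4-[benzyloxycarbonyl[3-[3-[3,4-bis(benzyloxy)phenyl]propanoylamino]propyl]amino]butyl]amino]-3-oxopropyl]-1,2-phenylene diacetate
Conditions: 3 (2 equiv), 4CzIPN (2 mol%), 2,4,6-triisopropylbenzenethiol (15 mol%), 2,4,6-collidine (1 equiv), degassed MeCN, blue LEDs (450 nm), rt
Reagents that add atoms: none
Why: Deprotonated 17 is oxidised by photoexcited 4CzIPN and loses CO2; the nucleophilic N,N-dialkylcarbamoyl radical adds to the terminal CH2 of the vinyl group of 3, the benzylic radical takes a hydrogen atom from the aryl thiol, and the thiyl radical is reduced by the catalyst radical anion and reprotonated by further 17, so the cycle is redox-neutral with CO2 as the only by-product. The closest known reaction type is the photoredox decarboxylative Giese-type hydrocarbamoylation of alkenes with oxamic acids, run with the thiol hydrogen-atom-transfer termination used for anti-Markovnikov radical hydrofunctionalisation of vinylarenes. No ring is closed and no stereocentre is formed. The step needs anti-Markovnikov regioselectivity, which is secured by the benzylic stabilisation of the adduct radical by the diacetoxyphenyl ring. It also needs the oxamate, not the alkene or a catechol ring, to be the species oxidised: the two acetates raise the oxidation potential of the styrene and make it a polarity-matched acceptor, and any reversible oxidation of the neutral dibenzyloxyarene is unproductive whereas oxidation of the carboxylate is made irreversible by loss of CO2. Chain growth of the styrene should be outrun by hydrogen-atom transfer from the thiol, and the excess of 3 should outrun a 1,5-hydrogen shift within the carbamoyl radical.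

**Step 9**
Reactants: 18 the fully protected coupling product from step 8
Product: 20 kukoamine B, via free catechol 19 (not isolated)
Conditions: 1.25 M HCl in MeOH, rt; then 10% Pd/C, H2 (1 atm), same solution, rt; filter, concentrate (dihydrochloride)
Reagents that add atoms: none
Why: Acid-catalysed methanolysis should remove the two aryl acetates while all amines are still carbamates (so no O-to-N acetyl transfer), and Pd-catalysed hydrogenolysis in the same acidic methanol then cleaves both benzyl ethers and both Cbz groups, the amines being protonated as they form.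

**Compound list**
1 | caffeic acid [(E)-3-(3,4-dihydroxyphenyl)prop-2-enoic acid] | OC(=O)/C=C/c1ccc(O)c(O)c1 | starting material
2 | 4-vinylcatechol (4-ethenylbenzene-1,2-diol), formed in situ | C=Cc1ccc(O)c(O)c1 | intermediate
3 | 3,4-diacetoxystyrene (4-ethenyl-1,2-phenylene diacetate) | C=Cc1ccc(OC(C)=O)c(OC(C)=O)c1 | intermediate
4 | dihydrocaffeic acid [3-(3,4-dihydroxyphenyl)propanoic acid] | OC(=O)CCc1ccc(O)c(O)c1 | starting material
5 | benzyl 3-[3,4-bis(benzyloxy)phenyl]propanoate | O=C(CCc1ccc(OCc2ccccc2)c(OCc2ccccc2)c1)OCc1ccccc1 | intermediate
6 | 1,3-diaminopropane | NCCCN | starting material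
7 | N-(3-aminopropyl)-3-[3,4-bis(benzyloxy)phenyl]propanamide | NCCCNC(=O)CCc1ccc(OCc2ccccc2)c(OCc2ccccc2)c1 | intermediate
8 | 4-aminobutanal diethyl acetal (4,4-diethoxybutan-1-amine) | CCOC(CCCN)OCC | starting material
9 | benzyl N-(3-oxopropyl)carbamate [3-(Cbz-amino)propanal] | O=CCCNC(=O)OCc1ccccc1 | starting material
10 | benzyl N-[3-(4,4-diethoxybutylimino)propyl]carbamate, formed in situ | CCOC(CCCN=CCCNC(=O)OCc1ccccc1)OCC | intermediate
11 | benzyl N-[3-(4,4-diethoxybutylamino)propyl]carbamate | CCOC(CCCNCCCNC(=O)OCc1ccccc1)OCC | intermediate
12 | ethyl 2-[[3-(benzyloxycarbonylamino)propyl](4,4-diethoxybutyl)amino]-2-oxoacetate | CCOC(CCCN(CCCNC(=O)OCc1ccccc1)C(=O)C(=O)OCC)OCC | intermediate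
13 | lithium 2-[[3-(benzyloxycarbonylamino)propyl](4,4-diethoxybutyl)amino]-2-oxoacetate, formed in situ | [Li+].[O-]C(=O)C(=O)N(CCCNC(=O)OCc1ccccc1)CCCC(OCC)OCC | intermediate
14 | 2-[[3-(benzyloxycarbonylamino)propyl](4-oxobutyl)amino]-2-oxoacetic acid | OC(=O)C(=O)N(CCCNC(=O)OCc1ccccc1)CCCC=O | intermediate
15 | imine of aldehyde 14 with amine 7 (oxamic acid with C=N in the butylene chain), formed in situ | OC(=O)C(=O)N(CCCNC(=O)OCc1ccccc1)CCCC=NCCCNC(=O)CCc1ccc(OCc2ccccc2)c(OCc2ccccc2)c1 | intermediate
16 | 2-[[3-(benzyloxycarbonylamino)propyl][4-[[3-[3-[3,4-bis(benzyloxy)phenyl]propanoylamino]propyl]amino]butyl]amino]-2-oxoacetic acid, formed in situ | OC(=O)C(=O)N(CCCNC(=O)OCc1ccccc1)CCCCNCCCNC(=O)CCc1ccc(OCc2ccccc2)c(OCc2ccccc2)c1 | intermediate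
17 | 2-[[3-(benzyloxycarbonylamino)propyl][4-[benzyloxycarbonyl[3-[3-[3,4-bis(benzyloxy)phenyl]propanoylamino]propyl]amino]butyl]amino]-2-oxoacetic acid | OC(=O)C(=O)N(CCCNC(=O)OCc1ccccc1)CCCCN(CCCNC(=O)CCc1ccc(OCc2ccccc2)c(OCc2ccccc2)c1)C(=O)OCc1ccccc1 | intermediate
18 | fully protected kukoamine B: two N-Cbz groups, O,O-dibenzyl on the secondary-amide catechol, O,O-diacetyl on the tertiary-amide catechol | CC(=O)Oc1ccc(CCC(=O)N(CCCNC(=O)OCc2ccccc2)CCCCN(CCCNC(=O)CCc2ccc(OCc3ccccc3)c(OCc3ccccc3)c2)C(=O)OCc2ccccc2)cc1OC(C)=O | intermediate
19 | as 18 but with the free catechol on the tertiary-amide arm, formed in situ | Oc1ccc(CCC(=O)N(CCCNC(=O)OCc2ccccc2)CCCCN(CCCNC(=O)CCc2ccc(OCc3ccccc3)c(OCc3ccccc3)c2)C(=O)OCc2ccccc2)cc1O | intermediate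
20 | kukoamine B | NCCCN(CCCCNCCCNC(=O)CCc1ccc(O)c(O)c1)C(=O)CCc1ccc(O)c(O)c1 | target

**Step count and risks**
Total step count: 9. Longest linear sequence: 6 steps (steps 4 to 9, from 8 and 9).

Most likely to fail, first: step 8. The excited photocatalyst may be quenched unproductively by the electron-rich dibenzyloxyarene, the carbamoyl radical may add to the styrene too slowly relative to an internal 1,5-hydrogen shift, or the styrene may telomerise. The fallback sets out from 17 and comes back at 18, and replaces the oxidative decarboxylation by a net-reductive radical generation. Acid 17 is esterified with N-hydroxyphthalimide (DIC, DMAP cat., CH2Cl2) to the N-hydroxyphthalimido oxamate F1. F1 is irradiated (blue LEDs) with Ru(bpy)3(PF6)2 and Hantzsch ester (1.5 equiv) in the presence of 3. Single-electron reduction of F1 releases the same carbamoyl radical without any oxidising excited state, and the Hantzsch ester, present in stoichiometric amount, serves as electron source and as hydrogen-atom donor to the benzylic radical, giving 18.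

Second: step 7. The primary amine may be alkylated twice, the aliphatic aldehyde may undergo aldol-type self-condensation while the imine forms, and the zwitterionic amino acid may be lost during the one-pot protection and extraction. The fallback sets out from 7 and comes back at 17. It changes the order of bond formation so that every nitrogen is an amide or carbamate before the oxalyl group is introduced, and no zwitterion is handled.
- 2,3-Dihydrofuran is hydrated with dilute aqueous HCl to 2-hydroxytetrahydrofuran F2.
- Reductive amination of F2 with 7 (NaBH(OAc)3) gives the amino alcohol N-[3-(4-hydroxybutylamino)propyl]-3-[3,4-bis(benzyloxy)phenyl]propanamide F3.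
- CbzCl gives the N-Cbz alcohol F4, and Dess–Martin oxidation gives the N-Cbz aldehyde F5.
- Reductive amination with commercial benzyl N-(3-aminopropyl)carbamate, used in excess, gives the secondary amine F6.
- Acylation with ethyl chlorooxoacetate gives the ethyl oxamate F7, and LiOH hydrolysis then gives 17.

Third: step 9. Hydrogenolysis may stall through poisoning of the catalyst by the liberated polyamine, the amines may be reductively N-methylated by methanol on palladium, and the catechols may oxidise in air during isolation. The fallback sets out from 18 and comes back at 20 without hydrogen or metal. Acidic methanolysis as in the route gives 19, which is freed from methanol and treated with BCl3 and pentamethylbenzene (CH2Cl2, −78 → 0 °C), then quenched with MeOH. The Lewis acid cleaves the aryl benzyl ethers and the benzyl carbamates, and the benzyl cations are captured by pentamethylbenzene. This fallback makes no new compound (F0).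

**Further compounds**
F1 | step 8 | N-hydroxyphthalimido ester of oxamic acid 17 | O=C(ON1C(=O)c2ccccc2C1=O)C(=O)N(CCCNC(=O)OCc1ccccc1)CCCCN(CCCNC(=O)CCc1ccc(OCc2ccccc2)c(OCc2ccccc2)c1)C(=O)OCc1ccccc1
F2 | step 7 | 2-hydroxytetrahydrofuran | OC1CCCO1
F3 | step 7 | N-[3-(4-hydroxybutylamino)propyl]-3-[3,4-bis(benzyloxy)phenyl]propanamide | OCCCCNCCCNC(=O)CCc1ccc(OCc2ccccc2)c(OCc2ccccc2)c1
F4 | step 7 | benzyl N-(4-hydroxybutyl)-N-[3-[3-[3,4-bis(benzyloxy)phenyl]propanoylamino]propyl]carbamate | OCCCCN(CCCNC(=O)CCc1ccc(OCc2ccccc2)c(OCc2ccccc2)c1)C(=O)OCc1ccccc1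
F5 | step 7 | benzyl N-(4-oxobutyl)-N-[3-[3-[3,4-bis(benzyloxy)phenyl]propanoylamino]propyl]carbamate | O=CCCCN(CCCNC(=O)CCc1ccc(OCc2ccccc2)c(OCc2ccccc2)c1)C(=O)OCc1ccccc1
F6 | step 7 | benzyl N-[4-[3-(benzyloxycarbonylamino)propylamino]butyl]-N-[3-[3-[3,4-bis(benzyloxy)phenyl]propanoylamino]propyl]carbamate | O=C(NCCCNCCCCN(CCCNC(=O)CCc1ccc(OCc2ccccc2)c(OCc2ccccc2)c1)C(=O)OCc1ccccc1)OCc1ccccc1
F7 | step 7 | ethyl ester of oxamic acid 17 | CCOC(=O)C(=O)N(CCCNC(=O)OCc1ccccc1)CCCCN(CCCNC(=O)CCc1ccc(OCc2ccccc2)c(OCc2ccccc2)c1)C(=O)OCc1ccccc1
F0 | step 9 | none | none
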